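## Retrosynthetic overview
- The lactol ring closes last. Global hydrogenolysis of a tetrabenzyl keto diester frees the west carboxylic acid, which adds to the C3 ketone, and C3 settles by equilibration.
- The keto diester comes from oxidation of a secondary alcohol. That alcohol is made by a late esterification of the primary OH of a west diol (33 heavy atoms) with an east acid (27 heavy atoms).
- The west diol comes from bromination and carboxylation of a 3-arylbutane-1,2-diol. This diol is made by copper-catalysed opening of a Sharpless epoxy alcohol with an aryl Grignard reagent, and inversion at the attacked carbon sets C4.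
- The aryl bromide comes from 3-bromophenol by ortho-metalation/methylation and C–H borylation/oxidation. The epoxy alcohol comes from but-2-yn-1-ol.
- The east benzene ring is built de novo from malonate and 3-methylpent-3-en-2-one (Michael–Dieckmann, then aromatisation). The west benzene ring is bought in, and the lactone ring is formed last.

Assumption: C3 is a lactol carbon that equilibrates through the open keto acid. Only C4 therefore has to be set by asymmetric synthesis, and C3 is taken to settle in the (3R) form under thermodynamic control.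

## Route

### West aryl bromide

Step 1
Reactants: 1 3-bromophenol
Product: 2 1-bromo-3-methoxybenzene
Conditions: MeI, K2CO3, acetone, reflux
Reagents that add atoms: iodomethane, CI
Why: Williamson ether synthesis, in which the phenoxide is O-methylated by SN2 attack on MeI while the aryl bromide stays inert.

Step 2
Reactants: 2 1-bromo-3-methoxybenzene
Product: 4 1-bromo-3-methoxy-2-methylbenzene, via aryllithium 3 (not isolated)
Conditions: LiN(iPr)2 (commercial solution), THF, −78 °C; then MeI, −78 °C → rt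
Reagents that add atoms: iodomethane, CI
Why: Directed ortho-metalation removes the most acidic C–H, the one flanked by Br and OMe, and the aryllithium is methylated at −78 °C, below the temperature at which it loses LiBr to an aryne.

Step 3
Reactants: 4 1-bromo-3-methoxy-2-methylbenzene
Product: 6 3-bromo-5-methoxy-4-methylphenol, via aryl pinacol boronate 5 (not isolated)
Conditions: [Ir(OMe)(cod)]2 (1 mol %), 4,4'-di-tert-butyl-2,2'-bipyridine (2 mol %), B2pin2, THF, 80 °C; then KHSO5 (as 2KHSO5·KHSO4·K2SO4), acetone/H2O, rt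
Reagents that add atoms: potassium peroxymonosulfate KHSO5, [K+].[O-]S(=O)(=O)OO
Why: Sterically controlled iridium-catalysed C–H borylation (Hartwig–Miyaura type) attacks the only C–H without an ortho neighbour, tolerates C–Br, and ipso-oxidation of the C–B bond gives the phenol in the same flask.

Step 4
Reactants: 6 3-bromo-5-methoxy-4-methylphenol
Product: 7 5-(benzyloxy)-1-bromo-3-methoxy-2-methylbenzene
Conditions: BnBr, K2CO3, DMF, rt
Reagents that add atoms: benzyl bromide, BrCc1ccccc1
Why: Williamson ether synthesis installs a benzyl ether that survives the Grignard, organolithium and mild acid steps and falls off in the final hydrogenolysis.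

### Epoxy alcohol

Step 5
Reactants: 8 but-2-yn-1-ol
Product: 9 (E)-but-2-en-1-ol
Conditions: LiAlH4, THF, reflux; aqueous work-up, distillation
Reagents that add atoms: none
Why: Hydroxyl-directed trans-hydroalumination of the propargylic alcohol gives only the E-alkene, which matters because any Z-isomer would later deliver the wrong C4 configuration.

Step 6
Reactants: 9 (E)-but-2-en-1-ol
Product: 10 [(2S,3S)-3-methyloxiran-2-yl]methanol
Conditions: Ti(OiPr)4 (5 mol %), L-(+)-diisopropyl tartrate (6 mol %), t-BuOOH (in decane), 4 Å molecular sieves, CH2Cl2, −20 °C; non-aqueous work-up, distillation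
Reagents that add atoms: tert-butyl hydroperoxide, CC(C)(C)OO
Why: Sharpless asymmetric epoxidation with the L-(+)-tartrate ligand delivers oxygen to the face of the E-allylic alcohol that gives the (2S,3S)-epoxide (about 95% ee), which carries the stereochemical information for C4.

### West diol

Step 7
Reactants: 7 5-(benzyloxy)-1-bromo-3-methoxy-2-methylbenzene; 10 [(2S,3S)-3-methyloxiran-2-yl]methanol
Product: 13 (2R,3S)-3-[5-(benzyloxy)-3-methoxy-2-methylphenyl]butane-1,2-diol, via aryl Grignard reagent 11 (not isolated), via lithium epoxy alkoxide 12 (not isolated)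
Conditions: 7, Mg, BrCH2CH2Br (cat.), THF, reflux; separately 10 (1.5 equiv), n-BuLi, THF, −78 °C; combine, CuI (10 mol %), −30 → 0 °C; aq NH4Cl
Reagents that add atoms: none
Why: Copper-catalysed SN2 epoxide opening by the aryl Grignard reagent occurs at epoxide C3, the less hindered carbon remote from the electron-withdrawing CH2O group, with clean inversion, which sets the (S) benzylic stereocentre (C4 of the target).

Step 8
Reactants: 13 (2R,3S)-3-[5-(benzyloxy)-3-methoxy-2-methylphenyl]butane-1,2-diol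
Product: 14 (4R)-4-{(1S)-1-[5-(benzyloxy)-3-methoxy-2-methylphenyl]ethyl}-2,2-dimethyl-1,3-dioxolane
Conditions: 2,2-dimethoxypropane, PPTS (cat.), CH2Cl2, rt
Reagents that add atoms: 2,2-dimethoxypropane, COC(C)(C)OC
Why: Acid-catalysed transketalisation gives the five-membered acetonide, which shields both OH groups from n-BuLi and lets any 1,3-diol regioisomer from step 7 be removed by chromatography.

Step 9
Reactants: 14 (4R)-4-{(1S)-1-[5-(benzyloxy)-3-methoxy-2-methylphenyl]ethyl}-2,2-dimethyl-1,3-dioxolane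
Product: 15 (4R)-4-{(1S)-1-[3-(benzyloxy)-2-bromo-5-methoxy-6-methylphenyl]ethyl}-2,2-dimethyl-1,3-dioxolane
Conditions: NBS (1.02 equiv), MeCN, −10 → 0 °C, dark
Reagents that add atoms: N-bromosuccinimide, O=C1CCC(=O)N1Br
Why: Electrophilic aromatic bromination goes para to OMe and ortho to OBn, because the other free position lies between two alkoxy groups and is screened by the OMe methyl group that the neighbouring C-methyl pushes towards it.

Step 10
Reactants: 15 (4R)-4-{(1S)-1-[3-(benzyloxy)-2-bromo-5-methoxy-6-methylphenyl]ethyl}-2,2-dimethyl-1,3-dioxolane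
Product: 18 benzyl 2-(benzyloxy)-6-{(1S)-1-[(4R)-2,2-dimethyl-1,3-dioxolan-4-yl]ethyl}-4-methoxy-5-methylbenzoate, via aryllithium 16 (not isolated), via lithium carboxylate 17 (not isolated)
Conditions: n-BuLi, THF, −78 °C; CO2 (dry gas), −78 °C → rt; evaporate; BnBr, DMF, 40 °C
Reagents that add atoms: carbon dioxide, O=C=O; benzyl bromide, BrCc1ccccc1
Why: Bromine–lithium exchange outruns any deprotonation at −78 °C, the aryllithium is carboxylated by CO2, and the hindered carboxylate is esterified at oxygen by SN2 alkylation, so the acetonide never meets acid.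

Step 11
Reactants: 18 benzyl 2-(benzyloxy)-6-{(1S)-1-[(4R)-2,2-dimethyl-1,3-dioxolan-4-yl]ethyl}-4-methoxy-5-methylbenzoate
Product: 19 benzyl 2-(benzyloxy)-6-[(2S,3R)-3,4-dihydroxybutan-2-yl]-4-methoxy-5-methylbenzoate
Conditions: AcOH/THF/H2O (3:1:1), 35 °C
Reagents that add atoms: none
Why: Mild acid-catalysed acetal hydrolysis frees the diol, while the benzyl ester, flanked by two ortho substituents and twisted out of the ring plane, resists lactonisation at this temperature.

### East acid

Step 12
Reactants: 20 malonic acid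
Product: 21 dimethyl malonate
Conditions: MeOH, H2SO4 (cat.), reflux
Reagents that add atoms: methanol, CO
Why: Fischer esterification is driven to the diester by the excess of methanol.

Step 13
Reactants: 21 dimethyl malonate; 22 (E)-3-methylpent-3-en-2-one
Product: 24 methyl 2,3-dimethyl-4,6-dioxocyclohexane-1-carboxylate (mixture of stereoisomers and enol tautomers), via Michael adduct 23 (not isolated)
Conditions: NaOMe (1.1 equiv), MeOH, reflux; then aq HCl
Reagents that add atoms: none
Why: Michael addition of the malonate anion to the enone β-carbon followed by a Dieckmann-type (intramolecular Claisen) condensation of the methyl ketone enolate on one ester closes the six-membered ring, is driven by deprotonation of the 1,3-dione, and creates only stereocentres that vanish in step 14.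

Step 14
Reactants: 24 methyl 2,3-dimethyl-4,6-dioxocyclohexane-1-carboxylate
Product: 26 methyl 2,4-dihydroxy-5,6-dimethylbenzoate, via bromodione 25 (not isolated)
Conditions: Br2 (1.0 equiv), DMF, 0 °C; then 80 °C
Reagents that add atoms: none
Why: Bromination–dehydrobromination aromatisation, in which the 1,3-dione is brominated at its active methylene and thermal loss of HBr with keto–enol tautomerisation gives the resorcinol ester with the two methyl groups at C5 and C6.

Step 15
Reactants: 26 methyl 2,4-dihydroxy-5,6-dimethylbenzoate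
Product: 27 methyl 2,4-bis(benzyloxy)-5,6-dimethylbenzoate
Conditions: BnBr (2.5 equiv), K2CO3, DMF, 60 °C
Reagents that add atoms: benzyl bromide, BrCc1ccccc1
Why: A double Williamson ether synthesis, with warming in DMF needed to alkylate the hydrogen-bonded 2-OH as well.

Step 16
Reactants: 27 methyl 2,4-bis(benzyloxy)-5,6-dimethylbenzoate
Product: 28 2,4-bis(benzyloxy)-5,6-dimethylbenzoic acid
Conditions: KOH (10 equiv), DMSO/H2O (4:1), 100 °C; then aq HCl
Reagents that add atoms: potassium hydroxide, [K+].[OH-]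
Why: Saponification of the doubly ortho-substituted methyl ester needs poorly solvated hydroxide and heat, which the benzyl ethers tolerate.

### Coupling and endgame

Step 17
Reactants: 19 benzyl 2-(benzyloxy)-6-[(2S,3R)-3,4-dihydroxybutan-2-yl]-4-methoxy-5-methylbenzoate; 28 2,4-bis(benzyloxy)-5,6-dimethylbenzoic acid
Product: 29 (2R,3S)-3-{3-(benzyloxy)-2-[(benzyloxy)carbonyl]-5-methoxy-6-methylphenyl}-2-hydroxybutyl 2,4-bis(benzyloxy)-5,6-dimethylbenzoate
Conditions: EDC·HCl (1.3 equiv), DMAP (0.3 equiv), CH2Cl2, 0 °C → rt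
Reagents that add atoms: none
Why: Steglich esterification, in which the acylpyridinium ion from hindered acid 28 is intercepted only by the unhindered primary OH, the secondary OH next to the aryl-bearing carbon stays free, and no stereocentre is touched.

Step 18
Reactants: 29 (2R,3S)-3-{3-(benzyloxy)-2-[(benzyloxy)carbonyl]-5-methoxy-6-methylphenyl}-2-hydroxybutyl 2,4-bis(benzyloxy)-5,6-dimethylbenzoate
Product: 30 (3S)-3-{3-(benzyloxy)-2-[(benzyloxy)carbonyl]-5-methoxy-6-methylphenyl}-2-oxobutyl 2,4-bis(benzyloxy)-5,6-dimethylbenzoate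
Conditions: DMP (1.3 equiv), CH2Cl2, 0 °C → rt
Reagents that add atoms: none
Why: Dess–Martin oxidation gives the ketone without base, and the C4 stereocentre survives because enolisation towards the doubly ortho-substituted aryl group would cost severe allylic strain.

Step 19
Reactants: 30 (3S)-3-{3-(benzyloxy)-2-[(benzyloxy)carbonyl]-5-methoxy-6-methylphenyl}-2-oxobutyl 2,4-bis(benzyloxy)-5,6-dimethylbenzoate
Product: 32 [(3R,4S)-3,8-dihydroxy-6-methoxy-4,5-dimethyl-1-oxo-3,4-dihydro-1H-isochromen-3-yl]methyl 2,4-dihydroxy-5,6-dimethylbenzoate, via open keto acid 31 (not isolated)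
Conditions: H2 (1 atm), 10% Pd/C, EtOAc, rt
Reagents that add atoms: none
Why: Catalytic hydrogenolysis removes three benzyl ethers and the benzyl ester under neutral conditions, and reversible lactol closure (ring–chain tautomerism) puts the 3-OH axial (anomeric effect) and trans to the pseudo-axial 4-methyl group with the acyloxymethyl group equatorial, which is the (3R,4S) isomer.

## Compound list
1 | 3-bromophenol | Oc1cccc(Br)c1 | starting material
2 | 1-bromo-3-methoxybenzene | COc1cccc(Br)c1 | intermediate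
3 | (2-bromo-6-methoxyphenyl)lithium (not isolated) | COc1cccc(Br)c1[Li] | intermediate
4 | 1-bromo-3-methoxy-2-methylbenzene | COc1cccc(Br)c1C | intermediate
5 | 2-(3-bromo-5-methoxy-4-methylphenyl)-4,4,5,5-tetramethyl-1,3,2-dioxaborolane (not isolated) | COc1cc(B2OC(C)(C)C(C)(C)O2)cc(Br)c1C | intermediate
6 | 3-bromo-5-methoxy-4-methylphenol | COc1cc(O)cc(Br)c1C | intermediate
7 | 5-(benzyloxy)-1-bromo-3-methoxy-2-methylbenzene | COc1cc(OCc2ccccc2)cc(Br)c1C | intermediate
8 | but-2-yn-1-ol | CC#CCO | starting material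
9 | (E)-but-2-en-1-ol | C/C=C/CO | intermediate
10 | [(2S,3S)-3-methyloxiran-2-yl]methanol | C[C@@H]1O[C@H]1CO | intermediate
11 | [5-(benzyloxy)-3-methoxy-2-methylphenyl]magnesium bromide (not isolated) | COc1cc(OCc2ccccc2)cc([Mg]Br)c1C | intermediate
12 | lithium [(2S,3S)-3-methyloxiran-2-yl]methanolate (not isolated) | C[C@@H]1O[C@H]1CO[Li] | intermediate
13 | (2R,3S)-3-[5-(benzyloxy)-3-methoxy-2-methylphenyl]butane-1,2-diol | C[C@@H](c1cc(OCc2ccccc2)cc(OC)c1C)[C@@H](O)CO | intermediate
14 | (4R)-4-{(1S)-1-[5-(benzyloxy)-3-methoxy-2-methylphenyl]ethyl}-2,2-dimethyl-1,3-dioxolane | C[C@@H](c1cc(OCc2ccccc2)cc(OC)c1C)[C@@H]1COC(C)(C)O1 | intermediate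
15 | (4R)-4-{(1S)-1-[3-(benzyloxy)-2-bromo-5-methoxy-6-methylphenyl]ethyl}-2,2-dimethyl-1,3-dioxolane | C[C@@H](c1c(Br)c(OCc2ccccc2)cc(OC)c1C)[C@@H]1COC(C)(C)O1 | intermediate
16 | aryllithium from 15, Li in place of Br (not isolated) | C[C@@H](c1c([Li])c(OCc2ccccc2)cc(OC)c1C)[C@@H]1COC(C)(C)O1 | intermediate
17 | lithium 2-(benzyloxy)-6-{(1S)-1-[(4R)-2,2-dimethyl-1,3-dioxolan-4-yl]ethyl}-4-methoxy-5-methylbenzoate (not isolated) | C[C@@H](c1c(C(=O)O[Li])c(OCc2ccccc2)cc(OC)c1C)[C@@H]1COC(C)(C)O1 | intermediate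
18 | benzyl 2-(benzyloxy)-6-{(1S)-1-[(4R)-2,2-dimethyl-1,3-dioxolan-4-yl]ethyl}-4-methoxy-5-methylbenzoate | C[C@@H](c1c(C(=O)OCc2ccccc2)c(OCc2ccccc2)cc(OC)c1C)[C@@H]1COC(C)(C)O1 | intermediate
19 | benzyl 2-(benzyloxy)-6-[(2S,3R)-3,4-dihydroxybutan-2-yl]-4-methoxy-5-methylbenzoate | C[C@@H](c1c(C(=O)OCc2ccccc2)c(OCc2ccccc2)cc(OC)c1C)[C@@H](O)CO | intermediate
20 | malonic acid | OC(=O)CC(=O)O | starting material
21 | dimethyl malonate | COC(=O)CC(=O)OC | intermediate
22 | (E)-3-methylpent-3-en-2-one | C/C=C(\C)C(C)=O | starting material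
23 | dimethyl 2-(3-methyl-4-oxopentan-2-yl)propanedioate, stereoisomer mixture (not isolated) | COC(=O)C(C(=O)OC)C(C)C(C)C(C)=O | intermediate
24 | methyl 2,3-dimethyl-4,6-dioxocyclohexane-1-carboxylate, stereoisomer mixture | COC(=O)C1C(C)C(C)C(=O)CC1=O | intermediate
25 | methyl 5-bromo-2,3-dimethyl-4,6-dioxocyclohexane-1-carboxylate, stereoisomer mixture (not isolated) | COC(=O)C1C(C)C(C)C(=O)C(Br)C1=O | intermediate
26 | methyl 2,4-dihydroxy-5,6-dimethylbenzoate | COC(=O)c1c(O)cc(O)c(C)c1C | intermediate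
27 | methyl 2,4-bis(benzyloxy)-5,6-dimethylbenzoate | COC(=O)c1c(OCc2ccccc2)cc(OCc2ccccc2)c(C)c1C | intermediate
28 | 2,4-bis(benzyloxy)-5,6-dimethylbenzoic acid | OC(=O)c1c(OCc2ccccc2)cc(OCc2ccccc2)c(C)c1C | intermediate
29 | (2R,3S)-3-{3-(benzyloxy)-2-[(benzyloxy)carbonyl]-5-methoxy-6-methylphenyl}-2-hydroxybutyl 2,4-bis(benzyloxy)-5,6-dimethylbenzoate | C[C@@H](c1c(C(=O)OCc2ccccc2)c(OCc2ccccc2)cc(OC)c1C)[C@@H](O)COC(=O)c1c(OCc2ccccc2)cc(OCc2ccccc2)c(C)c1C | intermediate
30 | (3S)-3-{3-(benzyloxy)-2-[(benzyloxy)carbonyl]-5-methoxy-6-methylphenyl}-2-oxobutyl 2,4-bis(benzyloxy)-5,6-dimethylbenzoate | C[C@@H](c1c(C(=O)OCc2ccccc2)c(OCc2ccccc2)cc(OC)c1C)C(=O)COC(=O)c1c(OCc2ccccc2)cc(OCc2ccccc2)c(C)c1C | intermediate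
31 | 2-[(2S)-4-(2,4-dihydroxy-5,6-dimethylbenzoyloxy)-3-oxobutan-2-yl]-6-hydroxy-4-methoxy-3-methylbenzoic acid (not isolated) | C[C@@H](c1c(C(=O)O)c(O)cc(OC)c1C)C(=O)COC(=O)c1c(O)cc(O)c(C)c1C | intermediate
32 | [(3R,4S)-3,8-dihydroxy-6-methoxy-4,5-dimethyl-1-oxo-3,4-dihydro-1H-isochromen-3-yl]methyl 2,4-dihydroxy-5,6-dimethylbenzoate | COc1cc(O)c2c(c1C)[C@H](C)[C@](O)(COC(=O)c1c(O)cc(O)c(C)c1C)OC2=O | target

## Step count
Total step count: 19.
Longest linear sequence: 12 steps (steps 1–4, 7–11 and 17–19; 1 → 2 → 4 → 6 → 7 → 13 → 14 → 15 → 18 → 19 → 29 → 30 → 32).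
The epoxide branch runs 10 steps to the target and the east acid branch 8.

## Steps most likely to fail, with fallbacks

**Step 7.**
- The risk: attack at epoxide C2 would give the useless 1,3-diol, and the ortho-methyl aryl nucleophile is slow on an internal epoxide.
- The fallback replaces the free alkoxide by an O-blocked epoxide, so that the substrate itself dictates the site of attack. It sets out from 10, with Grignard reagent 11 made from 7 as before.
- TrCl, Et3N and DMAP in CH2Cl2 give (2S,3S)-2-methyl-3-[(triphenylmethoxy)methyl]oxirane F1, whose trityl group screens C2.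
- Reagent 11 and CuI (10 mol %) in THF at −20 °C then open C3 with inversion. This gives (2R,3S)-3-[5-(benzyloxy)-3-methoxy-2-methylphenyl]-1-(triphenylmethoxy)butan-2-ol F2.
- TsOH (cat.) in MeOH/CH2Cl2 removes the trityl group, and the fallback comes back to the route at 13.

**Step 11.**
- The risk: the freed secondary OH can attack the neighbouring benzyl ester to give a 3,4-dihydroisocoumarin. This is a dead end, because C3 is then locked at the alcohol level.
- The fallback carries the west carboxyl group as a tert-butyl ester, which does not lactonise, and unmasks it by acidolysis only after the ketone is in place. It sets out from 15.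
- n-BuLi in THF at −78 °C gives aryllithium 16, and Boc2O then gives tert-butyl 2-(benzyloxy)-6-{(1S)-1-[(4R)-2,2-dimethyl-1,3-dioxolan-4-yl]ethyl}-4-methoxy-5-methylbenzoate F3.
- AcOH/THF/H2O gives tert-butyl 2-(benzyloxy)-6-[(2S,3R)-3,4-dihydroxybutan-2-yl]-4-methoxy-5-methylbenzoate F4.
- Steglich esterification with 28 gives (2R,3S)-3-{3-(benzyloxy)-2-[(tert-butoxy)carbonyl]-5-methoxy-6-methylphenyl}-2-hydroxybutyl 2,4-bis(benzyloxy)-5,6-dimethylbenzoate F5.
- DMP gives (3S)-3-{3-(benzyloxy)-2-[(tert-butoxy)carbonyl]-5-methoxy-6-methylphenyl}-2-oxobutyl 2,4-bis(benzyloxy)-5,6-dimethylbenzoate F6.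
- TFA/CH2Cl2 (1:4) at 0 °C cleaves the tert-butyl ester, and the keto acid closes to [(3R,4S)-8-(benzyloxy)-3-hydroxy-6-methoxy-4,5-dimethyl-1-oxo-3,4-dihydro-1H-isochromen-3-yl]methyl 2,4-bis(benzyloxy)-5,6-dimethylbenzoate F7.
- H2 over Pd/C in EtOAc brings the fallback back to the route at 32.

**Step 17.**
- The risk: acid 28 is doubly ortho-substituted, so acyl transfer may be slow. N-acylurea formation, acylation of the secondary OH or acyl migration could then compete.
- The fallback reverses the roles in the ester formation: the carboxylate becomes the nucleophile and the west fragment the alkylating agent. It sets out from 19.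
- TsCl, Et3N and Bu2SnO (cat.) in CH2Cl2 sulfonylate only the primary OH. This gives benzyl 2-(benzyloxy)-6-[(2S,3R)-3-hydroxy-4-(tosyloxy)butan-2-yl]-4-methoxy-5-methylbenzoate F8.
- DMP gives benzyl 2-(benzyloxy)-4-methoxy-5-methyl-6-[(2S)-3-oxo-4-(tosyloxy)butan-2-yl]benzoate F9.
- Acid 28 with Cs2CO3 in DMF at rt displaces the activated tosylate by SN2, and the fallback comes back to the route at 30.

## Further compounds
F1 | step 7 | (2S,3S)-2-methyl-3-[(triphenylmethoxy)methyl]oxirane | C[C@@H]1O[C@H]1COC(c1ccccc1)(c1ccccc1)c1ccccc1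
F2 | step 7 | (2R,3S)-3-[5-(benzyloxy)-3-methoxy-2-methylphenyl]-1-(triphenylmethoxy)butan-2-ol | C[C@@H](c1cc(OCc2ccccc2)cc(OC)c1C)[C@@H](O)COC(c1ccccc1)(c1ccccc1)c1ccccc1
F3 | step 11 | tert-butyl 2-(benzyloxy)-6-{(1S)-1-[(4R)-2,2-dimethyl-1,3-dioxolan-4-yl]ethyl}-4-methoxy-5-methylbenzoate | C[C@@H](c1c(C(=O)OC(C)(C)C)c(OCc2ccccc2)cc(OC)c1C)[C@@H]1COC(C)(C)O1
F4 | step 11 | tert-butyl 2-(benzyloxy)-6-[(2S,3R)-3,4-dihydroxybutan-2-yl]-4-methoxy-5-methylbenzoate | C[C@@H](c1c(C(=O)OC(C)(C)C)c(OCc2ccccc2)cc(OC)c1C)[C@@H](O)CO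
F5 | step 11 | (2R,3S)-3-{3-(benzyloxy)-2-[(tert-butoxy)carbonyl]-5-methoxy-6-methylphenyl}-2-hydroxybutyl 2,4-bis(benzyloxy)-5,6-dimethylbenzoate | C[C@@H](c1c(C(=O)OC(C)(C)C)c(OCc2ccccc2)cc(OC)c1C)[C@@H](O)COC(=O)c1c(OCc2ccccc2)cc(OCc2ccccc2)c(C)c1C
F6 | step 11 | (3S)-3-{3-(benzyloxy)-2-[(tert-butoxy)carbonyl]-5-methoxy-6-methylphenyl}-2-oxobutyl 2,4-bis(benzyloxy)-5,6-dimethylbenzoate | C[C@@H](c1c(C(=O)OC(C)(C)C)c(OCc2ccccc2)cc(OC)c1C)C(=O)COC(=O)c1c(OCc2ccccc2)cc(OCc2ccccc2)c(C)c1C
F7 | step 11 | [(3R,4S)-8-(benzyloxy)-3-hydroxy-6-methoxy-4,5-dimethyl-1-oxo-3,4-dihydro-1H-isochromen-3-yl]methyl 2,4-bis(benzyloxy)-5,6-dimethylbenzoate | COc1cc(OCc3ccccc3)c2c(c1C)[C@H](C)[C@](O)(COC(=O)c1c(OCc3ccccc3)cc(OCc3ccccc3)c(C)c1C)OC2=O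
F8 | step 17 | benzyl 2-(benzyloxy)-6-[(2S,3R)-3-hydroxy-4-(tosyloxy)butan-2-yl]-4-methoxy-5-methylbenzoate | C[C@@H](c1c(C(=O)OCc2ccccc2)c(OCc2ccccc2)cc(OC)c1C)[C@@H](O)COS(=O)(=O)c1ccc(C)cc1
F9 | step 17 | benzyl 2-(benzyloxy)-4-methoxy-5-methyl-6-[(2S)-3-oxo-4-(tosyloxy)butan-2-yl]benzoate | C[C@@H](c1c(C(=O)OCc2ccccc2)c(OCc2ccccc2)cc(OC)c1C)C(=O)COS(=O)(=O)c1ccc(C)cc1
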